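**Retrosynthetic overview**
- The strategy rests on C1 of five-membered ring A: a tertiary carbinol (OH, isopropyl) bonded to the C2 methylene and to ring-fusion carbon C8a. Ring A is therefore closed last by forming C1–C2, with a 2-iodoethyl arm on C3a adding to an isobutyryl ketone on C8a under SmI2 (Barbier).
- After ring A: acylation of O8, ene-type allylic oxidation at C7 to the C7 enone, α-face dihydroxylation of C5=C6, debenzylation.
- Before ring A: the seven-membered ring B is closed by ring-closing metathesis at C5=C6; the C1 carbonyl and C2 are held as a δ-lactone that isopropyllithium opens to the ketone, and C2–OH becomes the iodide.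
- C8, C8a and C3a all come from one dianionic ester-enolate Claisen rearrangement (C8a–C3a bond) of an (E)-dienyl ester of an (S)-β-hydroxy acid.
- Ring order: ring B (step 7), then ring A (step 11).

Key step: step 11

Remark on the chemistry: hydroazulene numbering (C1–C8a) is used for all intermediates, also before ring closure; O8 is carried as a silyl ether through the key step; alcohol 24 is taken as a C7 epimer mixture because C7 becomes a ketone; hydroxy ketone 18 may equilibrate with its cyclic hemiketal.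

**Step 1**
Reactants: 1 pent-1-en-4-yne
Product: 4 (2E)-3-methylhexa-2,5-dien-1-ol, via alkenylalane 2 (not isolated), via lithium alanate 3 (not isolated)
Conditions: Me3Al, Cp2ZrCl2 (0.2 equiv), CH2Cl2, 0 → 23 °C; n-BuLi, hexane/THF, −78 °C; (CH2O)n, 23 °C; 1 M HCl
Reagents that add atoms: trimethylaluminium C[Al](C)C; formaldehyde (from paraformaldehyde) C=O
Why: Negishi zirconium-catalysed carboalumination adds CH3 and Al syn across the terminal alkyne with the metal on the terminal carbon (the isolated alkene reacts far more slowly), and the alanate passes its alkenyl group to formaldehyde with retention, which fixes the E geometry (allyl trans to CH2OH) needed in step 5.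

**Step 2**
Reactants: 5 ethyl (3R)-4-chloro-3-hydroxybutanoate
Product: 6 ethyl [(2R)-oxiran-2-yl]acetate
Conditions: Ag2O, DME, 60 °C, dark
Reagents that add atoms: none
Why: Silver-assisted intramolecular Williamson closure of the chlorohydrin forms the epoxide without base, so the acidic ester α-position is not touched and the carbinol carbon keeps its configuration because none of its bonds is broken.

**Step 3**
Reactants: 6 ethyl [(2R)-oxiran-2-yl]acetate; 7 isopropenylmagnesium bromide
Product: 8 ethyl (3S)-3-hydroxy-5-methylhex-5-enoate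
Conditions: CuI (10 mol %), THF, −40 °C; 1 M HCl
Reagents that add atoms: none
Why: Copper-catalysed Grignard opening of a terminal epoxide takes place at the unsubstituted carbon much faster than addition to the ester at −40 °C, so the future C8 carbinol is untouched (the descriptor becomes S only through a priority change).

**Step 4**
Reactants: 8 ethyl (3S)-3-hydroxy-5-methylhex-5-enoate; 4 (2E)-3-methylhexa-2,5-dien-1-ol
Product: 9 (2E)-3-methylhexa-2,5-dien-1-yl (3S)-3-hydroxy-5-methylhex-5-enoate
Conditions: Ti(OEt)4 (0.2 equiv), 4 (1.5 equiv), PhMe, 100 °C, EtOH distilled off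
Reagents that add atoms: none
Why: Titanate-mediated transesterification exchanges ethoxide for the primary allylic alkoxide under neutral conditions and is driven by removal of ethanol, without dehydrating the β-hydroxy ester or moving the skipped diene.

**Step 5**
Reactants: 9 (2E)-3-methylhexa-2,5-dien-1-yl (3S)-3-hydroxy-5-methylhex-5-enoate
Product: 11 (2S,3S)-3-hydroxy-5-methyl-2-[(3S)-3-methylhexa-1,5-dien-3-yl]hex-5-enoic acid, via dilithium dianion 10 (not isolated)
Conditions: LiN(iPr)2 (2.1 equiv), THF, −78 → 23 °C; 1 M HCl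
Reagents that add atoms: none
Why: In this dianionic ester-enolate Claisen rearrangement the lithium chelate between alkoxide and enolate oxygens fixes the enolate geometry (C8 cis to OLi) and, as in Fráter–Seebach alkylations, directs the allyl terminus anti to the C8 side chain (sets C8a), while the chair transition state of the E alkene puts the allyl arm equatorial and CH3 axial (sets quaternary C3a).

**Step 6**
Reactants: 11 (2S,3S)-3-hydroxy-5-methyl-2-[(3S)-3-methylhexa-1,5-dien-3-yl]hex-5-enoic acid
Product: 13 methyl (2S,3S)-3-{[tert-butyl(dimethyl)silyl]oxy}-5-methyl-2-[(3S)-3-methylhexa-1,5-dien-3-yl]hex-5-enoate, via methyl ester 12 (not isolated)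
Conditions: TMSCHN2, PhMe/MeOH, 0 °C; concentrate; TBSOTf, 2,6-lutidine, CH2Cl2, 0 °C
Reagents that add atoms: (trimethylsilyl)diazomethane C[Si](C)(C)C=[N+]=[N-]; tert-butyldimethylsilyl triflate CC(C)(C)[Si](C)(C)OS(=O)(=O)C(F)(F)F
Why: Diazoalkane methylation of the acid and silyl triflate protection of the hindered secondary alcohol are standard protecting-group operations that leave the alkenes and stereocentres alone, and the silyl ether later blocks retro-aldol cleavage, proton quench and chelation-assisted ketone reduction.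

**Step 7**
Reactants: 13 methyl (2S,3S)-3-{[tert-butyl(dimethyl)silyl]oxy}-5-methyl-2-[(3S)-3-methylhexa-1,5-dien-3-yl]hex-5-enoate
Product: 14 methyl (1S,2S,7S)-7-{[tert-butyl(dimethyl)silyl]oxy}-2-ethenyl-2,5-dimethylcyclohept-4-ene-1-carboxylate
Conditions: second-generation Grubbs catalyst RuCl2(=CHPh)(PCy3)(H2IMes) (5 mol %), CH2Cl2 (5 mM), 40 °C
Reagents that add atoms: none
Why: In this ring-closing metathesis the ruthenium carbene loads on the unhindered allyl group and closes onto the 1,1-disubstituted methallyl alkene to give the trisubstituted cycloheptene (ring B, C5=C6), while the vinyl group on the quaternary carbon is too shielded to initiate.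

**Step 8**
Reactants: 14 methyl (1S,2S,7S)-7-{[tert-butyl(dimethyl)silyl]oxy}-2-ethenyl-2,5-dimethylcyclohept-4-ene-1-carboxylate
Product: 16 (4aS,9S,9aS)-9-{[tert-butyl(dimethyl)silyl]oxy}-4a,7-dimethyl-4,4a,5,8,9,9a-hexahydrocyclohepta[c]pyran-1(3H)-one, via hydroxy ester 15 (not isolated)
Conditions: 9-BBN, THF, 0 → 23 °C; NaOH, H2O2, 0 °C; then PPTS (cat.), PhH, 60 °C
Reagents that add atoms: hydrogen peroxide OO
Why: Anti-Markovnikov hydroboration–oxidation with 9-BBN picks the monosubstituted vinyl group over the trisubstituted ring alkene to give the primary C2 alcohol, and acid-catalysed lactonisation then ties O–C2 to C1 as a trans-fused δ-lactone without touching C8a.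

**Step 9**
Reactants: 16 (4aS,9S,9aS)-9-{[tert-butyl(dimethyl)silyl]oxy}-4a,7-dimethyl-4,4a,5,8,9,9a-hexahydrocyclohepta[c]pyran-1(3H)-one; 17 isopropyllithium
Product: 18 1-[(1S,2S,7S)-7-{[tert-butyl(dimethyl)silyl]oxy}-2-(2-hydroxyethyl)-2,5-dimethylcyclohept-4-en-1-yl]-2-methylpropan-1-one
Conditions: iPrLi (1.2 equiv), THF, −78 °C; AcOH, −78 °C
Reagents that add atoms: none
Why: Single addition of an organolithium to a δ-lactone at −78 °C stops at the lithium hemiketal, which opens on protonation to the hindered δ-hydroxy isopropyl ketone, and addition should be faster than deprotonation of the shielded C8a–H so that its configuration is kept.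

**Step 10**
Reactants: 18 1-[(1S,2S,7S)-7-{[tert-butyl(dimethyl)silyl]oxy}-2-(2-hydroxyethyl)-2,5-dimethylcyclohept-4-en-1-yl]-2-methylpropan-1-one
Product: 19 1-[(1S,2S,7S)-7-{[tert-butyl(dimethyl)silyl]oxy}-2-(2-iodoethyl)-2,5-dimethylcyclohept-4-en-1-yl]-2-methylpropan-1-one
Conditions: PPh3, imidazole, I2, CH2Cl2, 0 °C
Reagents that add atoms: iodine II
Why: Appel-type iodination converts the primary alcohol to the iodide by SN2 displacement of the alkoxyphosphonium ion under near-neutral conditions that neither enolise the ketone nor engage the ring alkene.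

**Step 11**
Reactants: 19 1-[(1S,2S,7S)-7-{[tert-butyl(dimethyl)silyl]oxy}-2-(2-iodoethyl)-2,5-dimethylcyclohept-4-en-1-yl]-2-methylpropan-1-one
Product: 20 (1R,3aR,8S,8aS)-8-{[tert-butyl(dimethyl)silyl]oxy}-3a,6-dimethyl-1-(propan-2-yl)-1,2,3,3a,4,7,8,8a-octahydroazulen-1-ol
Conditions: SmI2 (3 equiv, 0.1 M), NiI2 (2 mol %), THF, 0 °C, 19 added slowly; aq. NH4Cl
Reagents that add atoms: none
Why: SmI2 (divalent samarium, with NiI2 as electron-transfer catalyst) reduces the primary C–I bond and a second equivalent turns the C2 radical into a C2 organosamarium (trivalent samarium), which adds to the isobutyryl carbonyl carbon C1 and forms the C1–C2 bond; the closest known reaction type is the SmI2-mediated intramolecular Barbier cyclisation of ω-iodoalkyl ketones to cyclopentanols. Ring A closes in the 5-exo-trig mode, and the trans ring fusion is already fixed because the acyl group on C8a and the iodoethyl arm on C3a are trans on ring B. The new stereocentre C1 is controlled by the rotamer about C8a–C1: strain keeps the isopropyl group away from C8 and its silyloxy group and next to C8a–H, so C2, which can only arrive from the C3a side, adds to the face that leaves OH β (cis to the C3a methyl) and isopropyl α. The step needs carbonyl addition to win over 5-exo capture of the C2 radical by the C5=C6 alkene, over protonation of the C2 carbanion and over plain ketone reduction. The alkene capture would have to build a strained bridged bicyclo[4.2.1] skeleton and is outrun by fast radical reduction when 19 meets excess reductant; the other two are suppressed by the silyl ether on O8, which removes the acidic proton and the hydroxyl that would chelate samarium and speed ketyl formation. C8, C8a and C3a are unchanged because none of their bonds is broken.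

**Step 12**
Reactants: 20 (1R,3aR,8S,8aS)-8-{[tert-butyl(dimethyl)silyl]oxy}-3a,6-dimethyl-1-(propan-2-yl)-1,2,3,3a,4,7,8,8a-octahydroazulen-1-ol
Product: 21 (1R,3aR,8S,8aS)-3a,6-dimethyl-1-(propan-2-yl)-1,2,3,3a,4,7,8,8a-octahydroazulene-1,8-diol
Conditions: Bu4NF, THF, 23 → 40 °C
Reagents that add atoms: none
Why: Fluoride-mediated desilylation cleaves the secondary silyl ether through Si–F bond formation without affecting the tertiary alcohol or the alkene.

**Step 13**
Reactants: 21 (1R,3aR,8S,8aS)-3a,6-dimethyl-1-(propan-2-yl)-1,2,3,3a,4,7,8,8a-octahydroazulene-1,8-diol; 22 4-(benzyloxy)benzoic acid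
Product: 23 (1R,3aR,8S,8aS)-1-hydroxy-3a,6-dimethyl-1-(propan-2-yl)-1,2,3,3a,4,7,8,8a-octahydroazulen-8-yl 4-(benzyloxy)benzoate
Conditions: DCC, DMAP, CH2Cl2, 23 °C
Reagents that add atoms: none
Why: Steglich esterification acylates the secondary C8 alcohol while the tertiary C1 alcohol flanked by isopropyl and the ring fusion stays free, and C8 is not inverted because its C–O bond is not broken.

**Step 14**
Reactants: 23 (1R,3aR,8S,8aS)-1-hydroxy-3a,6-dimethyl-1-(propan-2-yl)-1,2,3,3a,4,7,8,8a-octahydroazulen-8-yl 4-(benzyloxy)benzoate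
Product: 25 (1R,3aR,8R,8aS)-1-hydroxy-3a,6-dimethyl-7-oxo-1-(propan-2-yl)-1,2,3,3a,4,7,8,8a-octahydroazulen-8-yl 4-(benzyloxy)benzoate, via allylic alcohol 24 (not isolated)
Conditions: SeO2 (0.5 equiv), t-BuOOH, CH2Cl2, 23 °C; then Dess–Martin periodinane, CH2Cl2, 23 °C
Reagents that add atoms: selenium dioxide O=[Se]=O; tert-butyl hydroperoxide CC(C)(C)OO
Why: SeO2 allylic oxidation (ene reaction at C5 with hydrogen transfer from the ring CH2 on the more substituted alkene end, then 2,3-sigmatropic shift) puts oxygen on C7 and returns the alkene to C5=C6, and Dess–Martin oxidation of the crude alcohol/enone mixture converges on the enone, so the C7 configuration does not matter.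

**Step 15**
Reactants: 25 (1R,3aR,8R,8aS)-1-hydroxy-3a,6-dimethyl-7-oxo-1-(propan-2-yl)-1,2,3,3a,4,7,8,8a-octahydroazulen-8-yl 4-(benzyloxy)benzoate
Product: 26 (1R,3aR,5S,6S,8R,8aS)-1,5,6-trihydroxy-3a,6-dimethyl-7-oxo-1-(propan-2-yl)decahydroazulen-8-yl 4-(benzyloxy)benzoate
Conditions: OsO4 (10 mol %), NMO, citric acid, t-BuOH/H2O, 23 °C
Reagents that add atoms: osmium tetroxide O=[Os](=O)(=O)=O; N-methylmorpholine N-oxide C[N+]1([O-])CCOCC1; water O
Why: Osmium-catalysed syn-dihydroxylation (citric acid keeps the catalyst turning over on the electron-poor enone alkene) should occur on the α face, anti to the β angular methyl on C3a that shields C5, which sets C5 and C6 with both hydroxyls α and cis to each other.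

**Step 16**
Reactants: 26 (1R,3aR,5S,6S,8R,8aS)-1,5,6-trihydroxy-3a,6-dimethyl-7-oxo-1-(propan-2-yl)decahydroazulen-8-yl 4-(benzyloxy)benzoate
Product: 27 (1R,3aR,5S,6S,8R,8aS)-1,5,6-trihydroxy-3a,6-dimethyl-7-oxo-1-(propan-2-yl)decahydroazulen-8-yl 4-hydroxybenzoate (CNP0241001.1)
Conditions: H2 (1 atm), Pd/C (10% palladium on carbon), EtOAc, 23 °C
Reagents that add atoms: none
Why: Hydrogenolysis of the benzyl aryl ether under neutral conditions frees the phenol without reducing the dialkyl ketone or cleaving the aryl ester, and no alkene remains to be reduced.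

**Compound list**
1 | pent-1-en-4-yne | C#CCC=C | starting material
2 | dimethyl[(1E)-2-methylpenta-1,4-dien-1-yl]alane | C=CC/C(C)=C/[Al](C)C | intermediate (not isolated)
3 | lithium butyl(dimethyl)[(1E)-2-methylpenta-1,4-dien-1-yl]alanate | [Li+].CCCC[Al-](C)(C)/C=C(C)/CC=C | intermediate (not isolated)
4 | (2E)-3-methylhexa-2,5-dien-1-ol | C=CC/C(C)=C/CO | intermediate
5 | ethyl (3R)-4-chloro-3-hydroxybutanoate | CCOC(=O)C[C@@H](O)CCl | starting material
6 | ethyl [(2R)-oxiran-2-yl]acetate | CCOC(=O)C[C@@H]1CO1 | intermediate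
7 | isopropenylmagnesium bromide | CC(=C)[Mg]Br | starting material
8 | ethyl (3S)-3-hydroxy-5-methylhex-5-enoate | CCOC(=O)C[C@@H](O)CC(C)=C | intermediate
9 | (2E)-3-methylhexa-2,5-dien-1-yl (3S)-3-hydroxy-5-methylhex-5-enoate | C=CC/C(C)=C/COC(=O)C[C@@H](O)CC(C)=C | intermediate
10 | dilithium alkoxide–enolate of 9 (chelated, C8 cis to OLi) | [Li+].[Li+].C=CC/C(C)=C/CO/C([O-])=C/[C@@H]([O-])CC(C)=C | intermediate (not isolated)
11 | (2S,3S)-3-hydroxy-5-methyl-2-[(3S)-3-methylhexa-1,5-dien-3-yl]hex-5-enoic acid | OC(=O)[C@H]([C@@H](O)CC(C)=C)[C@@](C)(CC=C)C=C | intermediate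
12 | methyl (2S,3S)-3-hydroxy-5-methyl-2-[(3S)-3-methylhexa-1,5-dien-3-yl]hex-5-enoate | COC(=O)[C@H]([C@@H](O)CC(C)=C)[C@@](C)(CC=C)C=C | intermediate (not isolated)
13 | methyl (2S,3S)-3-{[tert-butyl(dimethyl)silyl]oxy}-5-methyl-2-[(3S)-3-methylhexa-1,5-dien-3-yl]hex-5-enoate | COC(=O)[C@H]([C@@H](O[Si](C)(C)C(C)(C)C)CC(C)=C)[C@@](C)(CC=C)C=C | intermediate
14 | methyl (1S,2S,7S)-7-{[tert-butyl(dimethyl)silyl]oxy}-2-ethenyl-2,5-dimethylcyclohept-4-ene-1-carboxylate | COC(=O)[C@@H]1[C@@H](O[Si](C)(C)C(C)(C)C)CC(C)=CC[C@@]1(C)C=C | intermediate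
15 | methyl (1S,2S,7S)-7-{[tert-butyl(dimethyl)silyl]oxy}-2-(2-hydroxyethyl)-2,5-dimethylcyclohept-4-ene-1-carboxylate | COC(=O)[C@@H]1[C@@H](O[Si](C)(C)C(C)(C)C)CC(C)=CC[C@@]1(C)CCO | intermediate (not isolated)
16 | (4aS,9S,9aS)-9-{[tert-butyl(dimethyl)silyl]oxy}-4a,7-dimethyl-4,4a,5,8,9,9a-hexahydrocyclohepta[c]pyran-1(3H)-one | O=C1OCC[C@]2(C)CC=C(C)C[C@H](O[Si](C)(C)C(C)(C)C)[C@H]21 | intermediate
17 | isopropyllithium | [Li]C(C)C | starting material
18 | 1-[(1S,2S,7S)-7-{[tert-butyl(dimethyl)silyl]oxy}-2-(2-hydroxyethyl)-2,5-dimethylcyclohept-4-en-1-yl]-2-methylpropan-1-one | CC(C)C(=O)[C@@H]1[C@@H](O[Si](C)(C)C(C)(C)C)CC(C)=CC[C@@]1(C)CCO | intermediate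
19 | 1-[(1S,2S,7S)-7-{[tert-butyl(dimethyl)silyl]oxy}-2-(2-iodoethyl)-2,5-dimethylcyclohept-4-en-1-yl]-2-methylpropan-1-one (key-step precursor) | CC(C)C(=O)[C@@H]1[C@@H](O[Si](C)(C)C(C)(C)C)CC(C)=CC[C@@]1(C)CCI | intermediate
20 | (1R,3aR,8S,8aS)-8-{[tert-butyl(dimethyl)silyl]oxy}-3a,6-dimethyl-1-(propan-2-yl)-1,2,3,3a,4,7,8,8a-octahydroazulen-1-ol (key-step product) | CC(C)[C@]1(O)CC[C@]2(C)CC=C(C)C[C@H](O[Si](C)(C)C(C)(C)C)[C@H]21 | intermediate
21 | (1R,3aR,8S,8aS)-3a,6-dimethyl-1-(propan-2-yl)-1,2,3,3a,4,7,8,8a-octahydroazulene-1,8-diol | CC(C)[C@]1(O)CC[C@]2(C)CC=C(C)C[C@H](O)[C@H]21 | intermediate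
22 | 4-(benzyloxy)benzoic acid | OC(=O)c1ccc(OCc2ccccc2)cc1 | starting material
23 | (1R,3aR,8S,8aS)-1-hydroxy-3a,6-dimethyl-1-(propan-2-yl)-1,2,3,3a,4,7,8,8a-octahydroazulen-8-yl 4-(benzyloxy)benzoate | CC(C)[C@]1(O)CC[C@]2(C)CC=C(C)C[C@H](OC(=O)c3ccc(OCc4ccccc4)cc3)[C@H]21 | intermediate
24 | (1R,3aR,8R,8aS)-1,7-dihydroxy-3a,6-dimethyl-1-(propan-2-yl)-1,2,3,3a,4,7,8,8a-octahydroazulen-8-yl 4-(benzyloxy)benzoate (C7 epimers) | CC(C)[C@]1(O)CC[C@]2(C)CC=C(C)C(O)[C@H](OC(=O)c3ccc(OCc4ccccc4)cc3)[C@H]21 | intermediate (not isolated)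
25 | (1R,3aR,8R,8aS)-1-hydroxy-3a,6-dimethyl-7-oxo-1-(propan-2-yl)-1,2,3,3a,4,7,8,8a-octahydroazulen-8-yl 4-(benzyloxy)benzoate | CC(C)[C@]1(O)CC[C@]2(C)CC=C(C)C(=O)[C@H](OC(=O)c3ccc(OCc4ccccc4)cc3)[C@H]21 | intermediate
26 | (1R,3aR,5S,6S,8R,8aS)-1,5,6-trihydroxy-3a,6-dimethyl-7-oxo-1-(propan-2-yl)decahydroazulen-8-yl 4-(benzyloxy)benzoate | CC(C)[C@]1(O)CC[C@]2(C)C[C@H](O)[C@](C)(O)C(=O)[C@H](OC(=O)c3ccc(OCc4ccccc4)cc3)[C@H]21 | intermediate
27 | (1R,3aR,5S,6S,8R,8aS)-1,5,6-trihydroxy-3a,6-dimethyl-7-oxo-1-(propan-2-yl)decahydroazulen-8-yl 4-hydroxybenzoate | CC(C)[C@]1(O)CC[C@]2(C)C[C@H](O)[C@](C)(O)C(=O)[C@H](OC(=O)c3ccc(O)cc3)[C@H]21 | target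

**Step count**
Total steps: 16. Longest linear sequence: 15 steps (steps 2–16, from 5).

**Three steps most likely to fail**

1. Step 11 (key step). The C2 radical may be captured by the C5=C6 alkene or reduced to the ethyl compound before C2 reaches the carbonyl, or the ketone may be reduced first. Fallback: from 19, run the closure as a polar anionic cyclisation instead of an electron-transfer one. t-BuLi (2.1 equiv, Et2O/pentane, −78 °C) should exchange iodine for lithium faster than it attacks the hindered ketone, giving the alkyllithium F1, which adds to the C1 carbonyl within the molecule; protonation returns to the route at 20.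

2. Step 5. The rearrangement to the congested quaternary centre may stall, or the anti selectivity between C8 and C8a may erode at the temperature needed. Fallback: from 9, silylate O8 (TBSOTf, 2,6-lutidine) to the silyl ether F2 and run a classical Ireland–Claisen rearrangement through the (Z)-trimethylsilyl ketene acetal F3 (LiN(iPr)2, TMSCl, THF/HMPA, −78 → 60 °C). Here the ketene acetal geometry is set by the solvent and the face by 1,2-induction from the silyloxy centre, not by chelation. The rearranged silyl ester F4 is hydrolysed on work-up to the acid F5, diastereomers are separated, and TMSCHN2 methylation joins the route at 13.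

3. Step 14. The ene reaction may be slow or go to the C6 methyl group because the C7 methylene sits next to the electron-poor acyloxy carbon; acyl migration in the intermediate alcohol is a further loss path. Fallback: change the order so that the ene oxidation meets a C7 methylene next to a free carbinol and the oxidation state is then adjusted chemoselectively. From 21, SeO2/t-BuOOH should give the triol F6, MnO2 should oxidise only the allylic C7 hydroxyl to the hydroxy enone F7, and Steglich esterification of F7 with 22 (DCC, DMAP) joins the route at 25.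

**Further compounds**
F1 | step 11 | {2-[(1S,2R,7S)-7-{[tert-butyl(dimethyl)silyl]oxy}-2,5-dimethyl-1-(2-methylpropanoyl)cyclohept-4-en-2-yl]ethyl}lithium | CC(C)C(=O)[C@@H]1[C@@H](O[Si](C)(C)C(C)(C)C)CC(C)=CC[C@@]1(C)CC[Li]
F2 | step 5 | (2E)-3-methylhexa-2,5-dien-1-yl (3S)-3-{[tert-butyl(dimethyl)silyl]oxy}-5-methylhex-5-enoate | C=CC/C(C)=C/COC(=O)C[C@@H](O[Si](C)(C)C(C)(C)C)CC(C)=C
F3 | step 5 | (Z)-trimethylsilyl ketene acetal of F2 (C8 cis to OSiMe3) | C=CC/C(C)=C/CO/C(O[Si](C)(C)C)=C/[C@@H](O[Si](C)(C)C(C)(C)C)CC(C)=C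
F4 | step 5 | trimethylsilyl (2S,3S)-3-{[tert-butyl(dimethyl)silyl]oxy}-5-methyl-2-[(3S)-3-methylhexa-1,5-dien-3-yl]hex-5-enoate | C[Si](C)(C)OC(=O)[C@H]([C@@H](O[Si](C)(C)C(C)(C)C)CC(C)=C)[C@@](C)(CC=C)C=C
F5 | step 5 | (2S,3S)-3-{[tert-butyl(dimethyl)silyl]oxy}-5-methyl-2-[(3S)-3-methylhexa-1,5-dien-3-yl]hex-5-enoic acid | OC(=O)[C@H]([C@@H](O[Si](C)(C)C(C)(C)C)CC(C)=C)[C@@](C)(CC=C)C=C
F6 | step 14 | (1R,3aR,8R,8aS)-3a,6-dimethyl-1-(propan-2-yl)-1,2,3,3a,4,7,8,8a-octahydroazulene-1,7,8-triol (C7 epimers) | CC(C)[C@]1(O)CC[C@]2(C)CC=C(C)C(O)[C@H](O)[C@H]21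
F7 | step 14 | (1R,3aR,8R,8aS)-1,8-dihydroxy-3a,6-dimethyl-1-(propan-2-yl)-2,3,3a,4,8,8a-hexahydroazulen-7(1H)-one | CC(C)[C@]1(O)CC[C@]2(C)CC=C(C)C(=O)[C@H](O)[C@H]21
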